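The constants are invented.

How much product does this flask make in its run, when the coupling partner reaches the solution by dissolving from a solid?

    substrate + coupling partner → product, rate k1*[substrate]^0.5*[coupling partner]^0.5 (k1 = 0.23 h⁻¹)
    solid reagent ⇌ coupling partner, rate k2*(cs2 - [coupling partner]) while solid is left; crystals form when [coupling partner] > cs2 (cs2 = 14 mM, k2 = 8.9 h⁻¹)

substrate 0.080 M; solid reagent 1.10 equiv; time 80 min

* amount of product at 80 min, in percent of the substrate charged
* the change that raises the amount of product at 80 min, in percent of the substrate charged most ("none" if none brings more than 2 percentage points) (Thursday's / Monday's / none)
* amount of product at 80 min, in percent of the substrate charged, after Thursday's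

- as a solid, counted per litre of solution: solid reagent
- at the start none of the solid reagent is in solution
- run time (flask): 80 min

At the first moment, with no coupling partner in solution, dissolution delivers 0.125 M h⁻¹. The coupling, even with the partner at its solubility, runs at a ceiling rate r, the rate constant times the square root of substrate times solubility: 0.00770 M h⁻¹, far less than dissolution delivers. So the partner climbs towards its solubility with a lag τ, the inverse dissolution coefficient, 6.74 min, and the coupling, slower than dissolution at these rates, is the rate-limiting step.

My first estimate lets r run from the end of τ to the end of the flask's time. That gives 11.7%: the capped yield Y, the rate constant times the time less τ times the square root of solubility over substrate. The solid lasts through the flask's time, since by this estimate solution and coupling together take about 0.0234 M, less than the 0.0880 M charged.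

The weak link is the partner standing at its solubility. Dissolution must match the coupling, which needs a gap g below solubility, r over the dissolution coefficient: 0.865 mM. Through the square root this trims Y to 11.4%, my committed figure. Thursday's doubled solubility raises r by a factor of 1.41, and that factor applied to my figure gives 16.1%. Monday's doubled coefficient shortens τ by 3.37 min, worth 0.54 percentage points. My choice is Thursday's.

The forecast gives 11.5%, Thursday's and 16.1%, on the ground that “Dissolution is far faster than the reaction”.

The simulation gives 11.5%. Thursday's is best, adding 4.7 points to reach 16.2%, while Monday's adds 0.46 points.

In this flask the coupling partner reads 0.0132 M at 80.0 min, against 0.0131 M from solubility less g. The neighbouring flask holds 0.14 M of substrate, with the same equivalents and time. Its ceiling rate gives a gap of 1.14 mM, so the partner should stand at 0.0129 M, and it reads 0.0129 M. Its capped yield, Y scaled by the square root of the substrate ratio and trimmed the same way, is 8.52%, and that flask gives 8.66%.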